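Remark on the chemistry: atoms are numbered along the C15 chain (C1 = alkyne CH; ring = O plus C6–C10). The target is taken as (3Z,6S,7S,9R,10R,12E), which places all four ring substituents on one face.

## The problem

1. The target is an oxane (O, C6, C7, C8, C9, C10) whose four substituents are all cis: the pentenynyl arm at C6, Cl at C7, Br at C9 and the bromopentenyl arm at C10. In the chair with both arms equatorial the two halogens are syn-diaxial.
2. Both arms are joined through CH2 groups (C5, C11), so neither ring carbon next to oxygen is π-activated for ring closure. A chair-like haloetherification of a (Z)-C9=C10 alkene would also place C11 axial, so the ring cannot simply be closed with the halogens in place.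
3. C7 and C9 flank the C8 methylene in nearly identical environments yet must carry different halogens. The two sites therefore need a built-in difference.
4. Stereocontrol can be relayed: C6 can set C10 across the ring oxygen, C10 can set C9, and C6 can set C7, the first two by addition anti to the neighbouring arm. Both heteroatom-bearing centres must then be inverted by halide to give the axial, cis halides.
5. The (E)-bromoalkene carries Br on the fully substituted carbon with its two carbon substituents cis. Halo-Wittig reagents and trans-selective couplings of 1,1-dibromoalkenes tend to give the other isomer, so it must come from a syn H/Br addition to an alkyne.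
6. Fragile groups are the skipped (Z)-enyne, the axial secondary halides (E2 through antiperiplanar axial hydrogens; participation of the ring oxygen), the vinyl bromide (alkyllithiums, zerovalent palladium) and a β-alkoxy aldehyde on the way.
7. The enabling feature is the segment O–C6 / C7–C8–C9–C10, with heteroatoms at C7 and C9 and carbon arms at C6 and C10. This is the oxidation pattern of an Achmatowicz pyranone (C7 ketone, C8=C9 enone, C10 ketal carbon). That pyranone comes from a 2,5-disubstituted furan whose ring carbons are C7–C10 and whose carbinol supplies C6 and the ring oxygen.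

## Retrosynthesis

**Enyne last.** Target 25 is cut at C3=C4 to aldehyde 20 and 1,3-bis(triisopropylsilyl)propyne 21, via silyl enyne 24. A cut at C2–C3 (coupling of a vinyl iodide) would need palladium next to the vinyl bromide and one more step. The Peterson route brings C1–C3 in one operation with Z control. The precursor lacks the most fragile group; the forward step must be Z-selective and spare the halides.

**Aldehyde from an allyl group.** The C4 carbonyl of 20 is traced to the terminal alkene of 18. An allyl group is the most inert placeholder for CH2CHO through oxidation, acid, hydride and phosphine chemistry. The forward cleavage must choose the monosubstituted alkene over the bromoalkene.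

**Halogens by inversion, sites told apart by boron.** C9–Br of 18 is cut to the equatorial C9–OH of 17, and C7–Cl to the equatorial C7–OH of 15. The C9–O bond of 17 is traced back to the C9–B bond of 16. Compared with a free diol, the B/O difference orders the two substitutions without protecting groups. Chloride goes in first (unhindered axial entry, and a poor leaving group afterwards), bromide last. Two clean SN2 inversions are required, the second syn to an axial chloride.

**Enone as the 1,3-relationship.** The C7–H bond of 15 (hydride to ketone 14) and the C9–B bond of 14 (conjugate borylation of enone 13) are cut. The enone polarity guarantees C9, not C8, as the second heteroatom site. Enone 13 has only two stereocentres, and both new centres are relayed from the arms.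

**Key disconnection.** The C10–H bond of 13 is cut to hemiketal 12 (hydride to the oxocarbenium ion, cis to C6). Pyranone 12 is then traced by the Achmatowicz transform to furan 11. A C10–O cut in a saturated precursor would need C9 and C10 preformed and a 6-endo closure. Here the ring closes by hemiketalisation of an ene-dione whose Z geometry is fixed by the furan, and C10 is set afterwards. Precursor 11 is flat, with one stereocentre.

**Furan assembly.** The C10–C11 bond of 11 is cut to the dilithio derivative 10 of furyl carbinol 9 and allylic bromide 6. Bromide 6 already carries the complete bromoalkene with fixed geometry. Building that alkene later from an aldehyde would give the wrong isomer.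

**Building blocks.** Carbinol 9 is cut at C5–C6 to furfural 7 and allylstannane 8 by catalytic asymmetric allylation, the only external source of chirality. Bromide 6 goes back through alcohol 5, ester 4 and stannane 3 to ethyl pent-2-ynoate 1 by syn stannylcupration, which fixes H and the later Br cis.

## Roads not taken

**Alternative 1:** the most obvious plan cuts C10–O of an all-equatorial oxane diol. Epoxy alcohol A1 would close by 6-endo opening to oxane A2, followed by two inversions.
- With C11 sp3 nothing favours 6-endo over 5-exo opening, so the oxolane is the expected product unless a directing group is added and later removed.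
- A1 needs three stereocentres set in separate acyclic asymmetric steps before the ring exists.
- The C7 and C9 oxygens must be told apart by protecting-group steps.
- The chosen plan needs the same two inversions but gets ring, regiochemistry and site differentiation from the pyranone.

**Alternative 2:** the biomimetic plan forms C10–O, C9–Br and C7–Cl at once. A bromonium ion on C9=C10 of cis-epoxide A3 would be captured by the epoxide oxygen to give bicyclic oxonium ion A4, opened by chloride at C7.
- The epoxide oxygen must attack through the lone pair syn to C8, which in a cis-epoxide is also syn to C5. The 2,6-cis product then needs C11 and Br on the face of A4 that already holds C5. The kinetically preferred oxonium ion should therefore lead to the 2,6-trans series.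
- Chloride has no bias for C7 (oxane) over C6 (oxolane).
- The bromonium source must also ignore the enyne alkene.
- The chosen plan sets C10 by hydride delivery anti to the C6 arm, which gives cis.

**Alternative 3:** a C–C cleavage plan: furan and an oxyallyl cation give meso oxabicycle A5, whose bridge enforces the 2,6-cis relationship. Desymmetrisation and Baeyer–Villiger cleavage of the two-carbon bridge would release one arm as an acetate unit.
- The carbonyl of A5 sits at C8, the one ring carbon that must end as CH2, and C7 and C9 are bare. Oxygen would have to be moved twice, or a C8 ketone removed next to α-halogens.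
- The second arm would still have to be attached cis at an anomeric carbon.
- The Achmatowicz pyranone has oxygen exactly at C7 and an electrophilic C9, and is far shorter.

Key step: step 7

## Route

Step 1
Reactants: 1 ethyl pent-2-ynoate
Product: 3 ethyl (2E)-3-(trimethylstannyl)pent-2-enoate, via vinylcopper adduct 2 (not isolated)
Conditions: Me3SnSnMe3, MeLi, THF, −20 °C; CuBr·SMe2, −78 °C; then 1, MeOH, −78 °C
Reagents that add atoms: hexamethylditin C[Sn](C)(C)[Sn](C)(C)C
Why: Stannylcupration of a 2-ynoate: Me3Sn–Cu adds syn, tin to C3 and copper to C2, and protonation at −78 °C traps the kinetic adduct with retention, so tin and the new hydrogen are cis (E ester).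

Step 2
Reactants: 3 ethyl (2E)-3-(trimethylstannyl)pent-2-enoate
Product: 4 ethyl (2E)-3-bromopent-2-enoate
Conditions: Br2, CH2Cl2, −78 °C
Reagents that add atoms: bromine BrBr
Why: Bromodestannylation is an ipso electrophilic substitution with retention of alkene geometry, which fixes Br cis to the vinylic hydrogen.

Step 3
Reactants: 4 ethyl (2E)-3-bromopent-2-enoate
Product: 5 (2E)-3-bromopent-2-en-1-ol
Conditions: iBu2AlH (2.2 equiv), CH2Cl2, −78 °C
Reagents that add atoms: none
Why: Low-temperature 1,2-reduction of the enoate to the allylic alcohol; the vinyl bromide and the geometry are untouched.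

Step 4
Reactants: 5 (2E)-3-bromopent-2-en-1-ol
Product: 6 (2E)-1,3-dibromopent-2-ene
Conditions: CBr4, PPh3, CH2Cl2, 0 °C
Reagents that add atoms: carbon tetrabromide BrC(Br)(Br)Br
Why: Appel bromination by SN2 at the primary allylic carbon; transposition is disfavoured because the other allyl terminus is fully substituted.

Step 5
Reactants: 7 furfural; 8 allyltributylstannane
Product: 9 (1S)-1-(furan-2-yl)but-3-en-1-ol
Conditions: (S)-BINOL (10 mol%), Ti(OiPr)4 (10 mol%), 4 Å MS, CH2Cl2, −20 °C
Reagents that add atoms: none
Why: Keck asymmetric allylation: the BINOL–Ti(OiPr)4 Lewis acid should direct the allylstannane to the Si face of the aldehyde, giving the (S)-carbinol that becomes C6 and is the only centre set by an external chiral source.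

Step 6
Reactants: 9 (1S)-1-(furan-2-yl)but-3-en-1-ol; 6 (2E)-1,3-dibromopent-2-ene
Product: 11 (1S)-1-{5-[(2E)-3-bromopent-2-en-1-yl]furan-2-yl}but-3-en-1-ol, via dilithio derivative 10 (not isolated)
Conditions: n-BuLi (2.05 equiv), THF, −78 → 0 °C; then 6, −78 → 0 °C
Reagents that add atoms: none
Why: O,C-dilithiation of a furfuryl alcohol (alkoxide, then metalation of the furan α-position), followed by SN2 alkylation of the furyllithium by the allylic bromide; the C–Li end reacts much faster than the lithium alkoxide and the carbinol centre is not touched.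

Step 7
Reactants: 11 (1S)-1-{5-[(2E)-3-bromopent-2-en-1-yl]furan-2-yl}but-3-en-1-ol
Product: 12 (2S)-6-[(2E)-3-bromopent-2-en-1-yl]-6-hydroxy-2-(prop-2-en-1-yl)-2H-pyran-3(6H)-one (both C10 epimers)
Conditions: NBS (1.05 equiv), NaHCO3, NaOAc, THF/H2O 4:1, 0 °C
Reagents that add atoms: water O
Why: Achmatowicz rearrangement (oxidative ring expansion of a furfuryl alcohol). NBS attacks the electron-rich furan at an α-carbon, water adds to the resulting oxocarbenium ion, and loss of HBr opens the 2,5-dihydrofuran to the (Z)-ene-1,4-dione C7(=O)–C8=C9–C10(=O). The C6 hydroxyl then closes the six-membered ring on the C10 ketone by 6-exo-trig hemiketalisation, so the carbinol oxygen becomes the ring oxygen, C7 the ketone, C8=C9 the enone alkene and C10 the ketal carbon. C6 is not touched and keeps its configuration. The only new stereocentre, the C10 hemiketal, forms as an equilibrating mixture and is erased in step 8. The selectivity needed is oxidation of the furan in preference to the terminal alkene and the bromoalkene; the furan is by far the most electron-rich π system, and one equivalent of NBS under buffered aqueous conditions at 0 °C should secure it. The Z geometry of the ene-dione that ring closure requires is guaranteed because that alkene comes from the furan ring.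

Step 8
Reactants: 12 (2S)-6-[(2E)-3-bromopent-2-en-1-yl]-6-hydroxy-2-(prop-2-en-1-yl)-2H-pyran-3(6H)-one
Product: 13 (2S,6R)-6-[(2E)-3-bromopent-2-en-1-yl]-2-(prop-2-en-1-yl)-2H-pyran-3(6H)-one
Conditions: Et3SiH (5 equiv), CF3CO2H, CH2Cl2, −40 °C
Reagents that add atoms: none
Why: Ionic hydrogenation of the hemiketal: acid ionises C10–OH to the cyclic oxocarbenium ion and the silane delivers hydride to C10 from the face opposite the C6 allyl group, giving the 2,6-cis dihydropyranone; excess silane at low temperature should outrun loss of a C11 proton from the cation.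

Step 9
Reactants: 13 (2S,6R)-6-[(2E)-3-bromopent-2-en-1-yl]-2-(prop-2-en-1-yl)-2H-pyran-3(6H)-one
Product: 14 (2S,5S,6R)-6-[(2E)-3-bromopent-2-en-1-yl]-2-(prop-2-en-1-yl)-5-(4,4,5,5-tetramethyl-1,3,2-dioxaborolan-2-yl)oxan-3-one
Conditions: B2pin2, CuCl (5 mol%), DPEphos (5 mol%), NaOtBu (10 mol%), MeOH (2 equiv), THF, rt
Reagents that add atoms: bis(pinacolato)diboron CC1(C)OB(OC1(C)C)B1OC(C)(C)C(C)(C)O1
Why: Conjugate borylation of a cyclic enone by a monovalent copper boryl: the Cu–B unit adds to C9 on the face anti to the adjacent C10 arm (and to the C6 arm), so boron ends trans to both arms, and methanol protonates the copper enolate; isolated alkenes and the vinyl bromide are not expected to react at room temperature.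

Step 10
Reactants: 14 (2S,5S,6R)-6-[(2E)-3-bromopent-2-en-1-yl]-2-(prop-2-en-1-yl)-5-(4,4,5,5-tetramethyl-1,3,2-dioxaborolan-2-yl)oxan-3-one
Product: 15 (2S,3R,5S,6R)-6-[(2E)-3-bromopent-2-en-1-yl]-2-(prop-2-en-1-yl)-5-(4,4,5,5-tetramethyl-1,3,2-dioxaborolan-2-yl)oxan-3-ol
Conditions: NaBH4, MeOH/THF, −78 °C
Reagents that add atoms: none
Why: Hydride reduction of a 2-substituted oxan-3-one: the small hydride should attack axially (the ring oxygen removes one 1,3-diaxial hydrogen from that face), giving the equatorial C7 alcohol trans to the allyl group; the boronic ester is inert.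

Step 11
Reactants: 15 (2S,3R,5S,6R)-6-[(2E)-3-bromopent-2-en-1-yl]-2-(prop-2-en-1-yl)-5-(4,4,5,5-tetramethyl-1,3,2-dioxaborolan-2-yl)oxan-3-ol
Product: 16 2-[(2R,3S,5S,6S)-2-[(2E)-3-bromopent-2-en-1-yl]-5-chloro-6-(prop-2-en-1-yl)oxan-3-yl]-4,4,5,5-tetramethyl-1,3,2-dioxaborolane
Conditions: CCl4, P(n-Oct)3, toluene, 60 °C
Reagents that add atoms: carbon tetrachloride ClC(Cl)(Cl)Cl
Why: Appel chlorination with inversion: chloride displaces the C7 oxyphosphonium from the backside (SN2), turning the equatorial alcohol into the axial chloride cis to the C6 arm; the equatorial leaving group has no antiperiplanar hydrogen, which disfavours E2.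

Step 12
Reactants: 16 2-[(2R,3S,5S,6S)-2-[(2E)-3-bromopent-2-en-1-yl]-5-chloro-6-(prop-2-en-1-yl)oxan-3-yl]-4,4,5,5-tetramethyl-1,3,2-dioxaborolane
Product: 17 (2R,3S,5S,6S)-2-[(2E)-3-bromopent-2-en-1-yl]-5-chloro-6-(prop-2-en-1-yl)oxan-3-ol
Conditions: NaBO3·4H2O, THF/H2O 1:1, rt
Reagents that add atoms: sodium perborate [Na+].[O-]OB=O
Why: Oxidation of a secondary alkylboronic ester: carbon migrates from boron to oxygen with retention, unveiling the equatorial C9 alcohol only after C7 has been chlorinated; the mildly basic perborate should spare the secondary chloride.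

Step 13
Reactants: 17 (2R,3S,5S,6S)-2-[(2E)-3-bromopent-2-en-1-yl]-5-chloro-6-(prop-2-en-1-yl)oxan-3-ol
Product: 18 (2R,3R,5S,6S)-3-bromo-2-[(2E)-3-bromopent-2-en-1-yl]-5-chloro-6-(prop-2-en-1-yl)oxane
Conditions: CBr4, P(n-Oct)3, toluene, 70 °C
Reagents that add atoms: carbon tetrabromide BrC(Br)(Br)Br
Why: Appel bromination with inversion at C9: backside attack by bromide gives the axial bromide cis to the C10 arm and syn to the C7 chloride; the chloride is a poor leaving group toward bromide and should not be exchanged.

Step 14
Reactants: 18 (2R,3R,5S,6S)-3-bromo-2-[(2E)-3-bromopent-2-en-1-yl]-5-chloro-6-(prop-2-en-1-yl)oxane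
Product: 20 2-[(2S,3S,5R,6R)-5-bromo-6-[(2E)-3-bromopent-2-en-1-yl]-3-chlorooxan-2-yl]acetaldehyde, via vicinal diol 19 (not isolated)
Conditions: OsO4 (2 mol%), NMO, acetone/H2O, 0 °C; then NaIO4, THF/pH 7 buffer, 0 °C
Reagents that add atoms: N-methylmorpholine N-oxide C[N+]1([O-])CCOCC1; water O
Why: Dihydroxylation then glycol cleavage (Lemieux–Johnson type): OsO4 should select the monosubstituted terminal alkene over the electron-poor, hindered bromoalkene, and periodate cleaves the diol to the aldehyde under neutral conditions.

Step 15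
Reactants: 20 2-[(2S,3S,5R,6R)-5-bromo-6-[(2E)-3-bromopent-2-en-1-yl]-3-chlorooxan-2-yl]acetaldehyde; 21 1,3-bis(triisopropylsilyl)propyne
Product: 24 (2R,3R,5S,6S)-3-bromo-2-[(2E)-3-bromopent-2-en-1-yl]-5-chloro-6-[(2Z)-5-(triisopropylsilyl)pent-2-en-4-yn-1-yl]oxane, via lithiated propyne 22 (not isolated), via silyl alkoxide adduct 23 (not isolated)
Conditions: 21, n-BuLi, THF, −78 °C; then 20, −78 → 0 °C
Reagents that add atoms: none
Why: Peterson olefination: the bulky silyl-stabilised propargyl anion adds to the aldehyde and the β-silyl alkoxide undergoes syn elimination of silanolate, which should give the (Z)-enyne because the triisopropylsilyl groups control the geometry of addition; the stabilised anion at −78 °C should not exchange with the vinyl bromide.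

Step 16
Reactants: 24 (2R,3R,5S,6S)-3-bromo-2-[(2E)-3-bromopent-2-en-1-yl]-5-chloro-6-[(2Z)-5-(triisopropylsilyl)pent-2-en-4-yn-1-yl]oxane
Product: 25 (2R,3R,5S,6S)-3-bromo-2-[(2E)-3-bromopent-2-en-1-yl]-5-chloro-6-[(2Z)-pent-2-en-4-yn-1-yl]oxane
Conditions: Bu4NF, THF, 0 °C
Reagents that add atoms: none
Why: Fluoride-induced protodesilylation of the alkynylsilane releases the terminal alkyne; low temperature and short contact should keep E2 of the axial halides at bay.

## Compound list

1 | ethyl pent-2-ynoate | CCC#CC(=O)OCC | starting material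
2 | ethyl (2Z)-2-cuprio-3-(trimethylstannyl)pent-2-enoate (vinylcopper adduct) | CCOC(=O)/C([Cu])=C(\CC)[Sn](C)(C)C | intermediate (not isolated)
3 | ethyl (2E)-3-(trimethylstannyl)pent-2-enoate | CCOC(=O)/C=C(\CC)[Sn](C)(C)C | intermediate
4 | ethyl (2E)-3-bromopent-2-enoate | CCOC(=O)/C=C(\CC)Br | intermediate
5 | (2E)-3-bromopent-2-en-1-ol | OC/C=C(\CC)Br | intermediate
6 | (2E)-1,3-dibromopent-2-ene | BrC/C=C(\CC)Br | intermediate
7 | furfural | O=Cc1ccco1 | starting material
8 | allyltributylstannane | C=CC[Sn](CCCC)(CCCC)CCCC | starting material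
9 | (1S)-1-(furan-2-yl)but-3-en-1-ol | C=CC[C@H](O)c1ccco1 | intermediate
10 | lithium (1S)-1-(5-lithiofuran-2-yl)but-3-en-1-olate (dilithio derivative) | C=CC[C@H](O[Li])c1ccc([Li])o1 | intermediate (not isolated)
11 | (1S)-1-{5-[(2E)-3-bromopent-2-en-1-yl]furan-2-yl}but-3-en-1-ol | C=CC[C@H](O)c1ccc(C/C=C(\CC)Br)o1 | intermediate
12 | (2S)-6-[(2E)-3-bromopent-2-en-1-yl]-6-hydroxy-2-(prop-2-en-1-yl)-2H-pyran-3(6H)-one (C10 epimers) | C=CC[C@@H]1OC(O)(C/C=C(\CC)Br)C=CC1=O | intermediate
13 | (2S,6R)-6-[(2E)-3-bromopent-2-en-1-yl]-2-(prop-2-en-1-yl)-2H-pyran-3(6H)-one | C=CC[C@@H]1O[C@H](C/C=C(\CC)Br)C=CC1=O | intermediate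
14 | (2S,5S,6R)-6-[(2E)-3-bromopent-2-en-1-yl]-2-(prop-2-en-1-yl)-5-(4,4,5,5-tetramethyl-1,3,2-dioxaborolan-2-yl)oxan-3-one | C=CC[C@@H]1O[C@H](C/C=C(\CC)Br)[C@@H](B2OC(C)(C)C(C)(C)O2)CC1=O | intermediate
15 | (2S,3R,5S,6R)-6-[(2E)-3-bromopent-2-en-1-yl]-2-(prop-2-en-1-yl)-5-(4,4,5,5-tetramethyl-1,3,2-dioxaborolan-2-yl)oxan-3-ol | C=CC[C@@H]1O[C@H](C/C=C(\CC)Br)[C@@H](B2OC(C)(C)C(C)(C)O2)C[C@H]1O | intermediate
16 | 2-[(2R,3S,5S,6S)-2-[(2E)-3-bromopent-2-en-1-yl]-5-chloro-6-(prop-2-en-1-yl)oxan-3-yl]-4,4,5,5-tetramethyl-1,3,2-dioxaborolane | C=CC[C@@H]1O[C@H](C/C=C(\CC)Br)[C@@H](B2OC(C)(C)C(C)(C)O2)C[C@@H]1Cl | intermediate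
17 | (2R,3S,5S,6S)-2-[(2E)-3-bromopent-2-en-1-yl]-5-chloro-6-(prop-2-en-1-yl)oxan-3-ol | C=CC[C@@H]1O[C@H](C/C=C(\CC)Br)[C@@H](O)C[C@@H]1Cl | intermediate
18 | (2R,3R,5S,6S)-3-bromo-2-[(2E)-3-bromopent-2-en-1-yl]-5-chloro-6-(prop-2-en-1-yl)oxane | C=CC[C@@H]1O[C@H](C/C=C(\CC)Br)[C@H](Br)C[C@@H]1Cl | intermediate
19 | 3-[(2S,3S,5R,6R)-5-bromo-6-[(2E)-3-bromopent-2-en-1-yl]-3-chlorooxan-2-yl]propane-1,2-diol (carbinol epimers) | OCC(O)C[C@@H]1O[C@H](C/C=C(\CC)Br)[C@H](Br)C[C@@H]1Cl | intermediate (not isolated)
20 | 2-[(2S,3S,5R,6R)-5-bromo-6-[(2E)-3-bromopent-2-en-1-yl]-3-chlorooxan-2-yl]acetaldehyde | O=CC[C@@H]1O[C@H](C/C=C(\CC)Br)[C@H](Br)C[C@@H]1Cl | intermediate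
21 | 1,3-bis(triisopropylsilyl)propyne | CC(C)[Si](C(C)C)(C(C)C)CC#C[Si](C(C)C)(C(C)C)C(C)C | starting material
22 | 1-lithio-1,3-bis(triisopropylsilyl)propyne (lithiated propyne) | [Li]C(C#C[Si](C(C)C)(C(C)C)C(C)C)[Si](C(C)C)(C(C)C)C(C)C | intermediate (not isolated)
23 | lithium β-silyl alkoxide adduct of 20 and 22 (carbinol and silyl-bearing centres as mixture) | [Li]OC(C[C@@H]1O[C@H](C/C=C(\CC)Br)[C@H](Br)C[C@@H]1Cl)C(C#C[Si](C(C)C)(C(C)C)C(C)C)[Si](C(C)C)(C(C)C)C(C)C | intermediate (not isolated)
24 | (2R,3R,5S,6S)-3-bromo-2-[(2E)-3-bromopent-2-en-1-yl]-5-chloro-6-[(2Z)-5-(triisopropylsilyl)pent-2-en-4-yn-1-yl]oxane | CC(C)[Si](C#C/C=C\C[C@@H]1O[C@H](C/C=C(\CC)Br)[C@H](Br)C[C@@H]1Cl)(C(C)C)C(C)C | intermediate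
25 | (2R,3R,5S,6S)-3-bromo-2-[(2E)-3-bromopent-2-en-1-yl]-5-chloro-6-[(2Z)-pent-2-en-4-yn-1-yl]oxane | C#C/C=C\C[C@@H]1O[C@H](C/C=C(/Br)CC)[C@H](Br)C[C@@H]1Cl | target

## Step count and least certain steps

Total: 16 steps. Longest linear sequence: 15 steps (1, 2, 3, 4, 6, then 7–16); step 5 is a one-step branch.

**Step 7 (key step).** The most likely failure is loss of chemoselectivity: electrophilic bromine could be consumed at the terminal alkene (bromohydrin formation) or at the doubly activated C11 methylene, or the hemiketal could dehydrate under insufficient buffering. The fallback replaces electrophilic bromination by a cycloaddition. Starting from 11, photooxygenation with singlet oxygen (O2, rose bengal, visible light, CH2Cl2/MeOH, −78 °C) should give the furan endoperoxide F1 by [4+2] addition; isolated alkenes and the electron-poor bromoalkene react far more slowly. Reduction with Me2S gives the same (Z)-ene-dione, which closes to 12, where the route is rejoined.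

**Step 13.** Bromide must enter axially at C9, syn to the axial C7 chloride. If this backside attack is slow, participation of the antiperiplanar ring oxygen (retention, or ring contraction through a bicyclic oxonium ion), elimination, or epimerisation of the product by bromide exchange could take over at 70 °C. The fallback separates activation from displacement. Starting from 17, Tf2O and 2,6-lutidine in CH2Cl2 at −78 °C should give the C9 trifluoromethanesulfonate F6. Bu4NBr in toluene at −40 → 0 °C should then displace it with inversion well below the temperature at which E2 and halide exchange become competitive, rejoining the route at 18.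

**Step 10.** Facial selectivity of hydride delivery may be poor, giving partly the axial (cis) alcohol, which cannot be converted into the axial chloride by inversion. The fallback makes the wrong epimer on purpose and inverts it. Starting from 14, the bulky LiBH(s-Bu)3 (THF, −78 °C, non-oxidative work-up) should attack equatorially to give the cis alcohol F4. Mitsunobu inversion (4-nitrobenzoic acid, PPh3, DIAD) gives the trans 4-nitrobenzoate F5, and K2CO3 in MeOH returns the route to 15.

**Step 6.** Metalation of the furan α-position of the alkoxide may be incomplete, or the electrophile may be diverted by O-alkylation, by halogen–lithium exchange at the vinyl bromide, or by excess n-BuLi. The fallback reverses the order of furan substitution. Starting from 6 and commercial furan, 2-furyllithium (n-BuLi, THF, 0 °C) is alkylated to 2-[(2E)-3-bromopent-2-en-1-yl]furan F2. Vilsmeier–Haack formylation (POCl3, DMF) gives 5-[(2E)-3-bromopent-2-en-1-yl]furan-2-carbaldehyde F3. Keck allylation of F3 with 8 under the conditions of step 5 returns to 11.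

**Step 15 (with step 16).** The organolithium may act as a base on the β-alkoxy aldehyde (ring opening by β-elimination) or on the axial halides, Z-selectivity may erode, and fluoride in step 16 may cause E2. The fallback avoids both the carbanion and fluoride. Starting from 20, Stork–Zhao olefination (Ph3PCH2I iodide, NaN(SiMe3)2, THF, −78 °C) should give the (Z)-vinyl iodide F7. Sonogashira coupling with trimethylsilylacetylene (Pd(PPh3)4, CuI, iPr2NH, rt) should occur at the vinyl iodide much faster than at the trisubstituted vinyl bromide, giving silyl enyne F8. K2CO3 in MeOH at 0 °C then gives 25.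

## Further compounds

F1 | step 7 | 1-[(1S)-1-hydroxybut-3-en-1-yl]-4-[(2E)-3-bromopent-2-en-1-yl]-2,3,7-trioxabicyclo[2.2.1]hept-5-ene (furan endoperoxide, bridgehead epimers) | C=CC[C@H](O)C12OOC(C/C=C(\CC)Br)(O1)C=C2
F2 | step 6 | 2-[(2E)-3-bromopent-2-en-1-yl]furan | c1coc(C/C=C(\CC)Br)c1
F3 | step 6 | 5-[(2E)-3-bromopent-2-en-1-yl]furan-2-carbaldehyde | O=Cc1ccc(C/C=C(\CC)Br)o1
F4 | step 10 | (2S,3S,5S,6R)-6-[(2E)-3-bromopent-2-en-1-yl]-2-(prop-2-en-1-yl)-5-(4,4,5,5-tetramethyl-1,3,2-dioxaborolan-2-yl)oxan-3-ol | C=CC[C@@H]1O[C@H](C/C=C(\CC)Br)[C@@H](B2OC(C)(C)C(C)(C)O2)C[C@@H]1O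
F5 | step 10 | (2S,3R,5S,6R)-6-[(2E)-3-bromopent-2-en-1-yl]-2-(prop-2-en-1-yl)-5-(4,4,5,5-tetramethyl-1,3,2-dioxaborolan-2-yl)oxan-3-yl 4-nitrobenzoate | C=CC[C@@H]1O[C@H](C/C=C(\CC)Br)[C@@H](B2OC(C)(C)C(C)(C)O2)C[C@H]1OC(=O)c1ccc(cc1)[N+](=O)[O-]
F6 | step 13 | (2R,3S,5S,6S)-2-[(2E)-3-bromopent-2-en-1-yl]-5-chloro-6-(prop-2-en-1-yl)oxan-3-yl trifluoromethanesulfonate | C=CC[C@@H]1O[C@H](C/C=C(\CC)Br)[C@@H](OS(=O)(=O)C(F)(F)F)C[C@@H]1Cl
F7 | step 15 | (2R,3R,5S,6S)-3-bromo-2-[(2E)-3-bromopent-2-en-1-yl]-5-chloro-6-[(2Z)-3-iodoprop-2-en-1-yl]oxane | I/C=C\C[C@@H]1O[C@H](C/C=C(\CC)Br)[C@H](Br)C[C@@H]1Cl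
F8 | step 15 | (2R,3R,5S,6S)-3-bromo-2-[(2E)-3-bromopent-2-en-1-yl]-5-chloro-6-[(2Z)-5-(trimethylsilyl)pent-2-en-4-yn-1-yl]oxane | C[Si](C)(C)C#C/C=C\C[C@@H]1O[C@H](C/C=C(\CC)Br)[C@H](Br)C[C@@H]1Cl
A1 | alternative 1 | (4S,5R)-7-[(2S,3S)-3-[(2E)-3-bromopent-2-en-1-yl]oxiran-2-yl]-5-(tert-butyldimethylsilyloxy)hept-1-en-4-ol (trans-epoxy alcohol) | C=CC[C@H](O)[C@H](O[Si](C)(C)C(C)(C)C)C[C@@H]1O[C@H]1C/C=C(\CC)Br
A2 | alternative 1 | (2R,3S,5R,6S)-2-[(2E)-3-bromopent-2-en-1-yl]-5-(tert-butyldimethylsilyloxy)-6-(prop-2-en-1-yl)oxan-3-ol | C=CC[C@@H]1O[C@H](C/C=C(\CC)Br)[C@@H](O)C[C@H]1O[Si](C)(C)C(C)(C)C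
A3 | alternative 2 | (2S,3R)-2-[(2Z)-pent-2-en-4-yn-1-yl]-3-[(2Z,5E)-6-bromoocta-2,5-dien-1-yl]oxirane (cis-6,7-epoxide of the linear C15 chain) | C#C/C=C\C[C@@H]1O[C@@H]1C/C=C\C/C=C(/Br)CC
A4 | alternative 2 | 1-oxoniabicyclo[3.1.0]hexane ion with O bonded to C6, C7 and C10 and Br at C9 (diastereomer needed for the target) | C#C/C=C\C[C@@H]1[O+]2[C@@H]1C[C@@H](Br)[C@H]2C/C=C(/Br)CC
A5 | alternative 3 | meso-8-oxabicyclo[3.2.1]oct-6-en-3-one | O=C1C[C@H]2C=C[C@@H](C1)O2
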